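By 8.0 h the south-west flask had to show its excess of right-handed substrate, and I counted everything as fractions of the pair of substrates charged.

all flasks: left-handed substrate 0.20 M; right-handed substrate 0.20 M

| charge | partner | precatalyst | remark | time |
|---|---|---|---|---|
| south-west | 0.12 M | 20 mM | the very flask that is asked about, followed so far |  |
| west | 0.12 M | 30 mM | run made earlier |  |
| flask | 0.120 M | 20 mM |  | 8.0 h |

| run | time / h | right-handed substrate / % | left-handed substrate / % | left-handed product / % |
|---|---|---|---|---|
| south-west | 0.333 | 49.3 | 48.1 | 1.5 |
| south-west | 0.667 | 49.1 | 45.0 | 4.0 |
| south-west | 1.00 | 48.5 | 44.0 | 7.0 |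
| south-west | 2.00 | 48.0 | 40.2 | 11.2 |
| south-west | 4.00 | 47.8 | 36.7 | 13.5 |
| west | 0.667 | 49.3 | 44.2 | 6.0 |
| west | 2.00 | 48.7 | 37.8 | 11.6 |
| west | 4.00 | 47.6 | 36.0 | 14.7 |
| west | 6.00 | 48.2 | 35.7 | 15.7 |
| west | 8.00 | 47.7 | 33.8 | 16.1 |

(each reading ± 0.5 percentage points)

* whether the excess of right-handed substrate over left-handed substrate among what is left of the two reaches 95% by 8.0 h (yes / no)
* the highest excess of right-handed substrate over left-handed substrate among what is left of the two up to 8.0 h

- free catalyst is single-handed; left-handed substrate and right-handed substrate are mirror images of each other, charged as a racemate, each of them at the stated concentration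

1. In the south-west run left-handed substrate fell and right-handed substrate barely moved, so I followed left-handed product.

2. The need came first. With right-handed substrate read at 47.8%, an excess of 95% required left-handed product at 48.8%.

3. Partner, the limiting reagent, was charged at 30.0% of the pair, less than the need, even on a first round with none lost.

4. I went round again with the readings. The west run's 16.1% at 8.00 h gave 0.537 of left-handed product per partner charged, and I called this the partner yield.

5. Put back on the south-west flask's partner charge, the same as the west run's, this reading gave an estimate of 16.1%. The need was 3.03 times that, so I said no, with a top near 17.0%.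

6. The forecast said no and 15.5%, on the ground that “The stall therefore barely scales with catalyst loading”. My top stood higher than its number.

7. The flask gave no, with a top of 15.7%.

    partner + free catalyst + left-handed substrate → free catalyst + left-handed product (k = 4.00 M⁻² min⁻¹)
    partner + free catalyst + right-handed substrate → free catalyst + right-handed product (k = 0.520 M⁻² min⁻¹)
    partner ⇌ dormant form (K = 3.40, k = 0.00640 min⁻¹)
    2 free catalyst → spent catalyst (k = 0.0410 M⁻¹ min⁻¹)
    partner + precatalyst → free catalyst + spent reagent (k = 0.210 M⁻¹ min⁻¹)

At 8.00 h the flask kept 3.3% of its partner and held 15.2% of left-handed product, a partner yield of 0.507. For the forecast's no to fail, left-handed product had to reach the need. A neighbouring flask, charged with 0.48 M of partner, had a partner yield of 0.393. Its left-handed product of 47.1% stayed below the 49.1% needed there, and its top was 84.6%.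

All runs are simulated from invented constants; noise was put on by code.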